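The cyclopentanol ring (C1–C5) is cut at C1–C2 and C3–C4, so that the ethano bridge C2–C3 arrives as acrolein. One hydrogen-atom-transfer radical–polar crossover annulation makes both bonds: the tertiary C1 radical of a cycloheptenone adds to acrolein and the resulting enolate closes on the C4 ketone. It exploits the 1,3-relation of the methyl-bearing quaternary C1 and the isopropyl carbinol C4 across ring-fusion carbon C5, and sets C1 and C4. The precursor, a 6-hydroxy-5-isobutyryl-4-methylcyclohept-3-enone, comes from a furan–oxyallyl [4+3] adduct whose oxygen bridge is opened by SmI2; the furan oxygen ends as the ester oxygen on C6, and the surplus formyl carbon is excised later.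

Key step: step 6

Remark: atom numbers follow the target (C1 quaternary carbon with the methyl group, C2 and C3 ring CH2, C4 carbinol with isopropyl, C5 ring-fusion CH, C6 ester carbon, C7 CH2, C8 methylene-bearing carbon, C9 and C10 diol carbons); α is the ring face of the C6, C9 and C10 oxygens, β that of the C1 methyl group.
Assumption: compounds 2 and 4 are taken to be catalogue items.

Step 1
Reactants: 1 prop-1-yn-1-ylmagnesium bromide; 2 N-methoxy-N,2-dimethylpropanamide
Product: 3 2-methylhex-4-yn-3-one
Conditions: THF, 0 °C to rt; aq. HCl work-up
Reagents that add atoms: none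
Why: Weinreb ketone synthesis, in which the alkynyl Grignard reagent adds once to the N-methoxy-N-methylamide through a stable magnesium chelate that collapses to the ynone only on work-up.

Step 2
Reactants: 3 2-methylhex-4-yn-3-one; 4 4-phenyl-1,3-oxazole
Product: 6 2-methyl-1-(4-methylfuran-3-yl)propan-1-one, via oxazole–alkyne cycloadduct 5 (not isolated)
Conditions: neat, sealed tube, 200 °C
Reagents that add atoms: none
Why: Diels–Alder addition of the ynone across C2 and C5 of the oxazole is followed by retro-Diels–Alder loss of benzonitrile, so the two alkyne carbons become C3 and C4 of the furan whatever the orientation of the cycloaddition.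

Step 3
Reactants: 6 2-methyl-1-(4-methylfuran-3-yl)propan-1-one; 7 1,1,3,3-tetrabromopropan-2-one
Product: 9 rac-(1S,5R)-6-methyl-7-(2-methylpropanoyl)-8-oxabicyclo[3.2.1]oct-6-en-3-one, via dibromo cycloadduct 8 (not isolated)
Conditions: Zn–Cu couple, B(OEt)3, THF, rt; then Zn–Cu couple, NH4Cl, MeOH, −78 °C to rt
Reagents that add atoms: none
Why: Zinc generates the 1,3-dibromo-2-oxyallyl cation, which undergoes [4+3] cycloaddition to the furan (first bond at the furan carbon next to the methyl-bearing carbon), and zinc–copper couple then removes both bromine atoms; the two bridgehead centres (later C6 and C10) form together on one face and the product is racemic.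

Step 4
Reactants: 9 rac-(1S,5R)-6-methyl-7-(2-methylpropanoyl)-8-oxabicyclo[3.2.1]oct-6-en-3-one
Product: 10 rac-(5S,6S)-6-hydroxy-4-methyl-5-(2-methylpropanoyl)cyclohept-3-en-1-one
Conditions: SmI2, THF–MeOH, −78 °C
Reagents that add atoms: none
Why: Two-electron reduction of the enone expels the γ-oxygen at C10 (reductive cleavage of a vinylogous α-alkoxy ketone) and the samarium dienolate is protonated kinetically at C5 to give the β,γ-enone; the proton should be relayed by methanol bound to the neighbouring C6 samarium alkoxide, on the face of the C6 oxygen, which places the isobutyryl group trans to the hydroxyl (sets C5 relative to C6).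

Step 5
Reactants: 10 rac-(5S,6S)-6-hydroxy-4-methyl-5-(2-methylpropanoyl)cyclohept-3-en-1-one
Product: 11 (5S,6S)-6-hydroxy-4-methyl-5-(2-methylpropanoyl)cyclohept-3-en-1-one (recovered alcohol)
Conditions: Burkholderia cepacia lipase (immobilised), vinyl acetate, tBuOMe, 30 °C, stopped just past half conversion
Reagents that add atoms: none
Why: Lipase-catalysed acylative kinetic resolution of a secondary alcohol, in which the enzyme should acetylate the (6R)-enantiomer (large branched substituent C5, medium CH2 C7, as the empirical size rule for lipases predicts) and leave the (5S,6S)-alcohol, which is separated from the acetate by chromatography.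

Step 6
Reactants: 11 (5S,6S)-6-hydroxy-4-methyl-5-(2-methylpropanoyl)cyclohept-3-en-1-one; 12 prop-2-enal (acrolein)
Product: 14 trans-fused bicyclic hydroxy aldehyde (C3 formyl; C4 β-OH and α-isopropyl; C6 α-OH; C8 ketone; C1 β-methyl; H5 α; C3 epimers), via Giese-adduct enolate 13 (not isolated)
Conditions: Fe(acac)3 (0.5 equiv), PhSiH3, acrolein (excess), EtOH–ethylene glycol, 0 °C to rt
Reagents that add atoms: none
Why: An iron hydride formed from Fe(acac)3 and PhSiH3 transfers a hydrogen atom to C10 of the only alkene and gives the tertiary C1 radical, which adds to the β-carbon of acrolein (Giese addition, C1–C2 bond); reduction of the α-formyl radical gives the C3 enolate, which attacks the C4 ketone (intramolecular aldol addition, C3–C4 bond). The closest known reaction type is the hydrogen-atom-transfer-initiated radical–polar crossover annulation of a carbonyl-bearing alkene with an unsaturated aldehyde or ketone. The cyclopentane ring closes in the polar step as a 5-exo-trig (enolexo) aldol addition on the exocyclic C4 carbonyl. C1 is set by approach of acrolein to the ring face opposite the vicinal isobutyryl group on C5 (C2 α, methyl β, trans ring fusion); C4 is set in a closed aldol transition state that keeps the isopropyl group on the α face, away from the angular methyl group, and so places the hydroxyl β; C3 forms as a mixture that step 8 erases. The step needs chemoselective hydrogen-atom transfer, secured by the single electron-rich trisubstituted alkene, and closure on C4 and not on the C8 ring ketone, secured by the fused five-membered transition state being favoured over the bridged six-membered one.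

Step 7
Reactants: 14 trans-fused bicyclic hydroxy aldehyde
Product: 15 the corresponding C3 carboxylic acid (C3 epimers)
Conditions: NaClO2, NaH2PO4, 2-methylbut-2-ene, tBuOH–H2O, 0 °C to rt
Reagents that add atoms: sodium chlorite, [Na+].[O-]Cl=O
Why: Pinnick oxidation converts the aldehyde into the acid under buffered conditions that leave the ketone, the secondary and the tertiary alcohol untouched and remove the retro-aldol-prone β-hydroxy aldehyde.

Step 8
Reactants: 15 C3 carboxylic acid
Product: 16 4β,6α-dihydroxy bicyclic ketone (C8 ketone; C1 β-methyl; H5 α; C2 and C3 both CH2)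
Conditions: 9-mesityl-10-phenylacridinium tetrafluoroborate (cat.), (PhS)2 (cat.), iPr2NEt (cat.), CF3CH2OH, blue LEDs, rt
Reagents that add atoms: none
Why: Photoredox hydrodecarboxylation, in which the excited acridinium oxidises the carboxylate, loss of CO2 gives the secondary C3 radical and thiophenol returns a hydrogen atom, so the surplus carbon leaves and the C3 stereocentre disappears.

Step 9
Reactants: 16 4β,6α-dihydroxy bicyclic ketone
Product: 18 4β,6α-dihydroxy bicyclic enone (C8 ketone conjugated to C9=C10), via tris(trimethylsilyl) derivative 17 (not isolated)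
Conditions: LiN(iPr)2 (3.5 equiv), Me3SiCl, THF, −78 °C; solvent exchange; Pd(OAc)2, MeCN, rt; then dilute aq. HCl, THF, 0 °C
Reagents that add atoms: none
Why: Saegusa–Ito oxidation, in which the two lithium alkoxides formed first steer kinetic enolisation to C9, away from the C6 alkoxide, Pd(OAc)2 turns the silyl enol ether into the C9=C10 enone (C10 is the only β-position with hydrogen on that side) and dilute acid removes the two O-silyl groups.

Step 10
Reactants: 18 4β,6α-dihydroxy bicyclic enone; 19 3-methylbutanoic anhydride
Product: 20 6α-(3-methylbutanoyloxy)-4β-hydroxy bicyclic enone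
Conditions: DMAP (cat.), pyridine, CH2Cl2, 0 °C
Reagents that add atoms: none
Why: DMAP-catalysed acylation esterifies the secondary C6 hydroxyl while the hindered tertiary C4 hydroxyl stays free, and the low temperature and weak base should avoid β-elimination of the new ester.

Step 11
Reactants: 20 6α-(3-methylbutanoyloxy)-4β-hydroxy bicyclic enone
Product: 21 9α,10α-dihydroxy-6α-(3-methylbutanoyloxy)-4β-hydroxy bicyclic C8 ketone
Conditions: OsO4 (cat.), N-methylmorpholine N-oxide, citric acid, tBuOH–H2O, rt
Reagents that add atoms: osmium tetroxide, O=[Os](=O)(=O)=O; N-methylmorpholine N-oxide, C[N+]1([O-])CCOCC1; water, O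
Why: Upjohn dihydroxylation, in which OsO4 adds syn to the C9=C10 bond from the α face, opposite the axial C1 methyl group next to C10, so that the two hydroxyls are cis to each other and trans to the methyl group (sets C9 and C10).

Step 12
Reactants: 21 9α,10α-dihydroxy-6α-(3-methylbutanoyloxy)-4β-hydroxy bicyclic C8 ketone
Product: 22 (1R,3aS,4S,5R,8S,8aS)-1,4,5-trihydroxy-3a-methyl-6-methylidene-1-(propan-2-yl)decahydroazulen-8-yl 3-methylbutanoate (target)
Conditions: Zn, CH2Br2, TiCl4, THF–CH2Cl2, 0 °C to rt
Reagents that add atoms: dibromomethane, BrCBr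
Why: Takai–Lombardo methylenation, a non-basic titanium–zinc methylene transfer that is selective for the ketone over the ester, tolerates free hydroxyl groups when used in excess and avoids the retro-aldol cleavage and ester β-elimination that a basic ylide would cause.

Compound list
1 | prop-1-yn-1-ylmagnesium bromide | CC#C[Mg]Br | starting material
2 | N-methoxy-N,2-dimethylpropanamide | CC(C)C(=O)N(C)OC | starting material
3 | 2-methylhex-4-yn-3-one | CC#CC(=O)C(C)C | intermediate
4 | 4-phenyl-1,3-oxazole | c1ccc(cc1)-c1cocn1 | starting material
5 | 2-methyl-1-(5-methyl-3-phenyl-7-oxa-2-azabicyclo[2.2.1]hepta-2,5-dien-6-yl)propan-1-one (racemic; one of two possible regioisomers drawn) | O1C2N=C(c3ccccc3)C1C(C)=C2C(=O)C(C)C | intermediate (not isolated)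
6 | 2-methyl-1-(4-methylfuran-3-yl)propan-1-one | Cc1cocc1C(=O)C(C)C | intermediate
7 | 1,1,3,3-tetrabromopropan-2-one | BrC(Br)C(=O)C(Br)Br | starting material
8 | 2,4-dibromo derivative of 9 (racemic; bromine epimers) | O=C1C(Br)[C@@H]2O[C@H](C1Br)C(C)=C2C(=O)C(C)C | intermediate (not isolated)
9 | rac-(1S,5R)-6-methyl-7-(2-methylpropanoyl)-8-oxabicyclo[3.2.1]oct-6-en-3-one (racemate; enantiomer of the route drawn) | O=C1C[C@@H]2O[C@H](C1)C(C)=C2C(=O)C(C)C | intermediate
10 | rac-(5S,6S)-6-hydroxy-4-methyl-5-(2-methylpropanoyl)cyclohept-3-en-1-one (racemate; acyl and hydroxyl trans; enantiomer of the route drawn) | O=C1C[C@H](O)[C@@H](C(=O)C(C)C)C(C)=CC1 | intermediate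
11 | (5S,6S)-6-hydroxy-4-methyl-5-(2-methylpropanoyl)cyclohept-3-en-1-one | O=C1C[C@H](O)[C@@H](C(=O)C(C)C)C(C)=CC1 | intermediate
12 | prop-2-enal (acrolein) | C=CC=O | starting material
13 | C3 enolate of the Giese adduct (11 with H added at C10 and a 3-oxidoprop-2-enyl chain on the α face of C1) | O=C1C[C@H](O)[C@@H](C(=O)C(C)C)[C@](C)(CC=C[O-])CC1 | intermediate (not isolated)
14 | trans-fused bicyclic hydroxy aldehyde (C3 CHO, epimers; C4 β-OH, α-isopropyl; C6 α-OH; C8 ketone; C1 β-methyl; H5 α) | O=C1C[C@H](O)[C@@H]2[C@](C)(CC(C=O)[C@@]2(O)C(C)C)CC1 | intermediate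
15 | C3 carboxylic acid corresponding to 14 (C3 epimers) | O=C1C[C@H](O)[C@@H]2[C@](C)(CC(C(=O)O)[C@@]2(O)C(C)C)CC1 | intermediate
16 | 4β,6α-dihydroxy trans-fused bicyclic C8 ketone (C1 β-methyl, H5 α, C4 α-isopropyl) | O=C1C[C@H](O)[C@@H]2[C@](C)(CC[C@@]2(O)C(C)C)CC1 | intermediate
17 | C8 trimethylsilyl enol ether (C8=C9) of 16 with both hydroxyls as trimethylsilyl ethers | C[Si](C)(C)OC=1C[C@H](O[Si](C)(C)C)[C@@H]2[C@](C)(CC[C@@]2(O[Si](C)(C)C)C(C)C)CC1 | intermediate (not isolated)
18 | 4β,6α-dihydroxy bicyclic enone (C8 ketone, C9=C10) | O=C1C[C@H](O)[C@@H]2[C@](C)(CC[C@@]2(O)C(C)C)C=C1 | intermediate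
19 | 3-methylbutanoic anhydride | CC(C)CC(=O)OC(=O)CC(C)C | starting material
20 | 6α-(3-methylbutanoyloxy)-4β-hydroxy bicyclic enone | O=C1C[C@H](OC(=O)CC(C)C)[C@@H]2[C@](C)(CC[C@@]2(O)C(C)C)C=C1 | intermediate
21 | 9α,10α-dihydroxy-6α-(3-methylbutanoyloxy)-4β-hydroxy bicyclic C8 ketone | O=C1C[C@H](OC(=O)CC(C)C)[C@@H]2[C@](C)(CC[C@@]2(O)C(C)C)[C@H](O)[C@@H]1O | intermediate
22 | (1R,3aS,4S,5R,8S,8aS)-1,4,5-trihydroxy-3a-methyl-6-methylidene-1-(propan-2-yl)decahydroazulen-8-yl 3-methylbutanoate; in the numbering of the text (1S,4R,5S,6S,9R,10S) | C=C1C[C@H](OC(=O)CC(C)C)[C@@H]2[C@](C)(CC[C@@]2(O)C(C)C)[C@H](O)[C@@H]1O | target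

Total step count: 12. Longest linear sequence: 12 steps (from 1 and 2 to 22).

Steps most likely to fail

Step 6. The enolate may be protonated before it closes, it may close on the C8 ketone, or the aldol addition to the hindered C4 ketone may revert. Fallback (from 11, back at 14): the two bonds would be made in two operations. The same iron-hydride Giese addition to acrolein, quenched before any aldol closure, would give the open keto aldehyde F1. Enamine catalysis (pyrrolidine, AcOH, CH2Cl2, or L-proline, DMSO) would then close C3 on the C4 ketone by a 5-enolexo aldol addition to give 14.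

Step 4. Facial selectivity in the protonation of the dienolate at C5 may be poor or reversed, and the double bond may drift into conjugation. Fallback (from 9, back at 10): C5 would be set while the oxygen bridge still fixes the ring. Irradiation of 9 at 350 nm (benzene, catalytic imidazole) would deconjugate the enone by γ-hydrogen transfer from the C1 methyl group. The photodienol would take up its proton on the open exo face and give the exo-methylene ketone F2, with the isobutyryl group endo and so trans to the bridge oxygen. Et3SiH and BF3·OEt2 (CH2Cl2, −78 °C) would then cleave the allylic C10–O bond reductively, hydride entering at the exocyclic terminus, to give 10.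

Step 12. The methylenation may stall through chelation by the neighbouring diol, or the Lewis acid may trigger retro-aldol cleavage or β-elimination of the ester. Fallback (from 21, back at 22): the diol would be tied up as the acetonide F3 (2,2-dimethoxypropane, pyridinium p-toluenesulfonate, CH2Cl2). The ketone would be methylenated with Cp2TiMe2 (toluene, 65 °C) to give the methylidene acetonide F4, and aqueous acetic acid would remove the acetonide to give 22.

Further compounds
F1 | step 6 | open keto aldehyde: 11 with H added at C10 and a 3-oxopropyl group on the α face of C1 (methyl β) | O=C1C[C@H](O)[C@@H](C(=O)C(C)C)[C@](C)(CCC=O)CC1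
F2 | step 4 | rac-(1S,5R,7S)-6-methylidene-7-(2-methylpropanoyl)-8-oxabicyclo[3.2.1]octan-3-one (acyl endo; racemate, enantiomer of the route drawn) | O=C1C[C@@H]2O[C@H](C1)C(=C)[C@@H]2C(=O)C(C)C
F3 | step 12 | 9,10-O-isopropylidene derivative of 21 | O=C1C[C@H](OC(=O)CC(C)C)[C@@H]2[C@](C)(CC[C@@]2(O)C(C)C)[C@H](OC(C)(C)O3)[C@@H]13
F4 | step 12 | 9,10-O-isopropylidene derivative of 22 | C=C1C[C@H](OC(=O)CC(C)C)[C@@H]2[C@](C)(CC[C@@]2(O)C(C)C)[C@H](OC(C)(C)O3)[C@@H]13
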